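The zeta run, which is the flask asked about followed to 20.0 min, has X at 19% and 18% in its last two readings while Z still falls, and that levelling is what can be read.

in all of them: Z 0.80 M
- zeta: D 3.2 M; the very flask that is asked about, followed so far
- flask: D 3.20 M; time 40 min; volume of the second phase over the first 2.0

zeta run (percent of the Z charged)

| time / min | X / % | Z / % |
|---|---|---|
| 3.00 | 2 | 101 |
| 6.00 | 4 | 93 |
| 8.00 | 8 | 93 |
| 12.0 | 13 | 81 |
| 15.0 | 19 | 76 |
| 20.0 | 18 | 64 |

(readings scatter by 2 percentage points)

- what is said of X includes G
- in the second phase: D, G; everything else is in the first
- charges count per volume of the first phase; a concentration in a rate is the amount of a species over the volume of its own phase; every rate counts per litre of the first phase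
- the earlier runs were read with a standard deviation of 2 percentage points
- the earlier runs hold the two phases in the same ratio of volumes as the flask asked about

- how much X and G together there is at 40 min, in percent of the Z charged
- part of the Z charged that has reacted at 40 min

Follow one molecule, taking each Z lost to become X, with G counted in X. X then waits until it leaves. While X holds level (a quasi-steady state, within the scatter of 2 percentage points), it leaves as fast as it is fed. Z falls by 0.0213 min⁻¹ of the charge between 12.0 min and 20.0 min, so the level amount over that feed reads 8.71 min. This is the lifetime of X, and the chance of surviving to a given age is exp(−age/lifetime).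

Over the same window Z falls with a first-order constant of 0.0294 min⁻¹. Carried on, that leaves 35.5% at 40 min, so 64.5% has reacted. Feed times lifetime then gives 9.09% of X and G. The weak link is that X present was made earlier, when Z stood higher. Weighing each past feed by its survival divides that figure by 0.744, and the reckoning commits to 12.2%.

The forecast takes a share of about 0.55 of the reacted Z “With selectivity around 0.55” and stands at 35%, above this reckoning, with 64% reacted.

The flask gives 17.7% with 68.5% reacted, so the forecast's yield is 17 points high. At 40.0 min, G stands at 5.97% of the Z charged, which is a third of that sum. The computed Z of 32%, put through the same lifetime reckoning, gives 10.9%, which is 6.8 points below the flask.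

    Z + E → X (k = 0.00170 L mol⁻¹ s⁻¹)
    X → J (k = 0.00130 s⁻¹)
    X ⇌ G, rate k3*([X] - [G]/K3) per volume of the first phase (partition coefficient = 2.30, kL = 2.30 × 10⁻⁴ s⁻¹)
    X → L (k = 5.60 × 10⁻⁴ s⁻¹)
    E ⇌ D, rate k5*([E] - [D]/K5) per volume of the first phase (partition coefficient = 2.20, kL = 0.00120 s⁻¹)

The neighbour flask, the same charge read at 10 min, is still filling. An early feed of 0.0158 min⁻¹ from the zeta run, times the lifetime, times 1 minus exp(−time/lifetime), gives 9.40%. The computed flask holds 10.3%, with 15.1% reacted.

The runs come from a simulation with constants of no real substance; scatter was added.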